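## Retrosynthetic overview
1. Target ⇐ its aryl O-TBS ether (fluoride desilylation last, so the dialdehyde never meets strong base).
2. Key C–O bond A (ester C–O, made together with C11=O): that ether ⇐ 1β,11-epoxydrim-7-en-12-al (a peri-fused oxolane) + O-silylated p-coumaric acid, by acylative–oxidative ether opening.
3. Key C–O bond B (C1–O, sets C1): the oxolane ⇐ 8α-acetoxydriman-11-ol by alkoxy-radical δ-C–H etherification; acetate elimination (Δ7) and allylic oxidation (C12) then give the enal.
4. 8α-Acetoxydriman-11-ol ⇐ (+)-sclareolide (MeLi, cyclic enol ether, ozonolysis). Rings A and B are bought with sclareolide; the only ring made is the temporary oxolane (closed in step 3, opened in step 7).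

Assumption: drimane numbering is used from compound 4 on (C11 on C9, C12 on C8, C15 on C10; β = face of the C10 methyl) and labdane numbering for 2 and 3; commercial (+)-sclareolide and (E)-p-coumaric acid are the starting materials.

## Route

Step 1
Reactants: 1 (+)-sclareolide
Product: 3 8α,12-epoxy-14,15,16-trinorlabd-11-ene, via hydroxy methyl ketone 2 (not isolated)
Conditions: MeLi (1.1 equiv), THF, −78 °C; H2O quench; crude in toluene, PPTS (5 mol %), 4 Å sieves, 50 °C
Reagents that add atoms: methyllithium, [Li]C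
Why: 1,2-addition of the organolithium to the lactone stops at the ketone stage because the lithium hemiketalate persists at −78 °C, and acid-catalysed cyclodehydration of the γ-hydroxy ketone (through its hemiketal) gives the endocyclic enol ether; C5, C8, C9 and C10 are carried over unchanged from sclareolide.

Step 2
Reactants: 3 8α,12-epoxy-14,15,16-trinorlabd-11-ene
Product: 5 8α-acetoxydriman-11-ol, via 8α-acetoxydriman-11-al 4 (not isolated)
Conditions: O3, CH2Cl2–MeOH (5:1), −78 °C; Me2S, −78 → 0 °C; then NaBH4, −40 °C; AcOH quench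
Reagents that add atoms: ozone, [O-][O+]=O
Why: Criegee ozonolysis of the electron-rich enol ether leaves the former ketone carbon on the ring oxygen as an acetate (the tertiary 8α-oxygen emerges protected) and C11 as an aldehyde, which borohydride reduces cold to the primary alcohol before 1,3-acetyl migration or β-elimination can occur; no stereocentre is touched.

Step 3
Reactants: 5 8α-acetoxydriman-11-ol
Product: 7 8α-acetoxy-1β,11-epoxydrimane, via alkyl hypoiodite 6 (not isolated)
Conditions: PhI(OAc)2 (1.5 equiv), I2 (1.0 equiv), cyclohexane–CH2Cl2, visible light (W lamp), 30 °C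
Reagents that add atoms: none
Why: Suárez hypoiodite reaction: O–I homolysis gives the C11 alkoxy radical, which abstracts the equatorial C1 hydrogen (secondary, peri to C11) by 1,5-hydrogen atom transfer in preference to the primary C12/C15 methyl hydrogens, and oxidative C–O ring closure follows; the tether can reach only the equatorial position of C1, so the new C1–O bond is β.

Step 4
Reactants: 7 8α-acetoxy-1β,11-epoxydrimane
Product: 8 1β,11-epoxydrim-7-ene
Conditions: TsOH·H2O (10 mol %), toluene, 70 °C, stopped at full conversion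
Reagents that add atoms: none
Why: acid-promoted E1 loss of the tertiary acetate with kinetic removal of the axial C7 proton gives the trisubstituted Δ7 olefin, the regiochemistry seen when 11-oxygenated driman-8α-ols are dehydrated with acid; the dialkyl ether and all stereocentres are unaffected.

Step 5
Reactants: 8 1β,11-epoxydrim-7-ene
Product: 9 1β,11-epoxydrim-7-en-12-al
Conditions: SeO2 (1.5 equiv), 1,4-dioxane (2% H2O), 90 °C
Reagents that add atoms: selenium dioxide, O=[Se]=O
Why: Riley allylic oxidation (ene reaction, then 2,3-sigmatropic shift) takes place at the methyl group on the more substituted olefin carbon (CH3 before CH), as known for drimenyl acetate, and the allylic alcohol is oxidised on to the conjugated C12 aldehyde without moving the double bond.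

Step 6
Reactants: 10 (E)-p-coumaric acid
Product: 12 (E)-4-(tert-butyldimethylsilyloxy)cinnamic acid, via bis-silyl derivative 11 (not isolated)
Conditions: TBSCl (2.2 equiv), imidazole (4.5 equiv), DMF, 25 °C; then AcOH–THF–H2O (3:1:1), 25 °C
Reagents that add atoms: tert-butyldimethylsilyl chloride, CC(C)(C)[Si](C)(C)Cl
Why: exhaustive silylation followed by selective hydrolysis of the far more labile silyl ester (standard silyl protection) leaves the phenol masked and the acid free; the E double bond is untouched.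

Step 7
Reactants: 9 1β,11-epoxydrim-7-en-12-al; 12 (E)-4-(tert-butyldimethylsilyloxy)cinnamic acid
Product: 16 1β-[(E)-4-(tert-butyldimethylsilyloxy)cinnamoyloxy]drim-7-ene-11,12-dial, via acyl triflate 13 (not isolated), via primary triflate 14 (not isolated), via alkoxysulfonium triflate 15 (not isolated)
Conditions: 12 (1.3 equiv), Tf2O (1.25 equiv), 2,6-di-tert-butyl-4-methylpyridine (1.5 equiv), CH2Cl2, −40 °C; add 9, −40 → 0 °C; DMSO (10 equiv), 0 °C; then Et3N (4 equiv), −20 → 0 °C
Reagents that add atoms: dimethyl sulfoxide, CS(C)=O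
Why: Proposed new method: one-flask acylative–oxidative opening of a cyclic ether to an ω-acyloxy aldehyde, in which the carboxylic–triflic mixed anhydride 13 acylates the ether oxygen of 9, triflate opens the acyloxonium ion by SN2 attack at the primary C11 (the secondary, neopentyl-type C1–O bond is never broken, so the 1β configuration from step 3 is kept in the new ester, and the electron-poor enal olefin cannot participate), DMSO displaces the primary triflate of 14 to give 15, and Et3N collapses 15 through the sulfur ylide to the C11 aldehyde at low temperature without epimerising C9; the closest known reaction types are ether cleavage by carboxylic–sulfonic mixed anhydrides and the Kornblum (Swern-type alkoxysulfonium) oxidation, which have not been merged into a direct ether-to-acyloxy-aldehyde conversion.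

Step 8
Reactants: 16 1β-[(E)-4-(tert-butyldimethylsilyloxy)cinnamoyloxy]drim-7-ene-11,12-dial
Product: 17 1β-[(E)-4-hydroxycinnamoyloxy]drim-7-ene-11,12-dial (CNP0187624.1)
Conditions: HF·pyridine, pyridine–THF, 0 °C
Reagents that add atoms: none
Why: fluoride-induced cleavage of the aryl silyl ether (standard desilylation) in a buffered, weakly acidic medium frees the phenol without touching the cinnamate ester, the enal or the epimerisable C9 centre.

## Compound list
1 | (+)-sclareolide (natural configuration, 8α-O, 9β-CH2) | CC1(C)CCC[C@]2(C)[C@H]3CC(=O)O[C@]3(C)CC[C@@H]12 | starting material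
2 | 8α-hydroxy-14,15,16-trinorlabdan-12-one (C9β-CH2C(=O)CH3, tertiary 8α-OH; in equilibrium with its cyclic hemiketal) | CC1(C)CCC[C@]2(C)[C@@H](CC(C)=O)[C@](C)(O)CC[C@@H]12 | intermediate
3 | 8α,12-epoxy-14,15,16-trinorlabd-11-ene (2-methyl-4,5-dihydrofuran fused at C8–C9, ring oxygen 8α) | CC1(C)CCC[C@]2(C)[C@H]3C=C(C)O[C@]3(C)CC[C@@H]12 | intermediate
4 | 8α-acetoxydriman-11-al (9β-CHO) | CC1(C)CCC[C@]2(C)[C@@H](C=O)[C@](C)(OC(C)=O)CC[C@@H]12 | intermediate
5 | 8α-acetoxydriman-11-ol | CC1(C)CCC[C@]2(C)[C@@H](CO)[C@](C)(OC(C)=O)CC[C@@H]12 | intermediate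
6 | 8α-acetoxydriman-11-yl hypoiodite | CC1(C)CCC[C@]2(C)[C@@H](COI)[C@](C)(OC(C)=O)CC[C@@H]12 | intermediate
7 | 8α-acetoxy-1β,11-epoxydrimane (oxolane bridging C1β-O and C11) | CC1(C)CC[C@H]2OC[C@H]3[C@](C)(OC(C)=O)CC[C@@H]1[C@]23C | intermediate
8 | 1β,11-epoxydrim-7-ene | CC1(C)CC[C@H]2OC[C@H]3C(C)=CC[C@@H]1[C@]23C | intermediate
9 | 1β,11-epoxydrim-7-en-12-al | CC1(C)CC[C@H]2OC[C@H]3C(C=O)=CC[C@@H]1[C@]23C | intermediate
10 | (E)-p-coumaric acid | OC(=O)/C=C/c1ccc(O)cc1 | starting material
11 | tert-butyldimethylsilyl (E)-4-(tert-butyldimethylsilyloxy)cinnamate | CC(C)(C)[Si](C)(C)OC(=O)/C=C/c1ccc(O[Si](C)(C)C(C)(C)C)cc1 | intermediate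
12 | (E)-4-(tert-butyldimethylsilyloxy)cinnamic acid | CC(C)(C)[Si](C)(C)Oc1ccc(/C=C/C(=O)O)cc1 | intermediate
13 | (E)-4-(tert-butyldimethylsilyloxy)cinnamoyl trifluoromethanesulfonate (mixed anhydride) | CC(C)(C)[Si](C)(C)Oc1ccc(/C=C/C(=O)OS(=O)(=O)C(F)(F)F)cc1 | intermediate
14 | 1β-[(E)-4-(tert-butyldimethylsilyloxy)cinnamoyloxy]-11-(trifluoromethanesulfonyloxy)drim-7-en-12-al | CC1(C)CC[C@@H](OC(=O)/C=C/c2ccc(O[Si](C)(C)C(C)(C)C)cc2)[C@]2(C)[C@@H](COS(=O)(=O)C(F)(F)F)C(C=O)=CC[C@@H]12 | intermediate
15 | dimethyl{[1β-[(E)-4-(tert-butyldimethylsilyloxy)cinnamoyloxy]-12-oxodrim-7-en-11-yl]oxy}sulfonium trifluoromethanesulfonate | CC1(C)CC[C@@H](OC(=O)/C=C/c2ccc(O[Si](C)(C)C(C)(C)C)cc2)[C@]2(C)[C@@H](CO[S+](C)C)C(C=O)=CC[C@@H]12.[O-]S(=O)(=O)C(F)(F)F | intermediate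
16 | 1β-[(E)-4-(tert-butyldimethylsilyloxy)cinnamoyloxy]drim-7-ene-11,12-dial | CC1(C)CC[C@@H](OC(=O)/C=C/c2ccc(O[Si](C)(C)C(C)(C)C)cc2)[C@]2(C)[C@@H](C=O)C(C=O)=CC[C@@H]12 | intermediate
17 | 1β-[(E)-3-(4-hydroxyphenyl)prop-2-enoyloxy]drim-7-ene-11,12-dial (5α-H, 9α-H, 10β-CH3) | CC1(C)CC[C@@H](OC(=O)/C=C/c2ccc(O)cc2)[C@]2(C)[C@@H](C=O)C(C=O)=CC[C@@H]12 | target

## Step count and risks
Total step count: 8. Longest linear sequence: 7 (steps 1–5, 7 and 8, from 1).

The three steps most likely to fail:

Step 7 (the proposed new step). The triflate opening of the hindered acyloxonium ion may be slow. Ionisation at C1 (with methyl shift), capture of the primary triflate by the neighbouring ester carbonyl, acylation of the aryl silyl ether, or C9 epimerisation by Et3N could compete. The fallback uses known chemistry, sets out from 9 and 12 and comes back at 16. Acid 12 is converted with (COCl)2 and catalytic DMF into (E)-4-(tert-butyldimethylsilyloxy)cinnamoyl chloride F1. F1 and NaI in MeCN give (E)-4-(tert-butyldimethylsilyloxy)cinnamoyl iodide F2 in the flask. F2 cleaves the oxolane of 9 (acyl iodide ether cleavage, iodide attacking the primary C11) to 1β-[(E)-4-(tert-butyldimethylsilyloxy)cinnamoyloxy]-11-iododrim-7-en-12-al F3. Kornblum oxidation of F3 (AgBF4, DMSO, 20 °C) goes through the alkoxysulfonium tetrafluoroborate F4, which Et3N at 0 °C converts into 16.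

Step 4. The C8 cation can also lose the C9 proton (tetrasubstituted Δ8(9) olefin, not disfavoured by the oxolane) or a C12 proton (exocyclic olefin), and prolonged acid equilibrates towards Δ8(9). The fallback replaces the E1 step by a stereoelectronically controlled sequence, sets out from 7 and comes back at 9 (step 5 is then not needed). LiAlH4 in THF removes the acetate to give 1β,11-epoxydriman-8α-ol F5. SOCl2 and pyridine in CH2Cl2 at −78 °C give 1β,11-epoxydrim-8(12)-ene F6 by E2, because only the C12 hydrogens are antiperiplanar to the equatorial C8–O bond. mCPBA with NaHCO3 epoxidises the α face to 1β,11:8α,12-diepoxydrimane F7. Et2Al(tmp) (diethylaluminium 2,2,6,6-tetramethylpiperidide) in toluene at 0 °C removes the less hindered C7 proton and gives 1β,11-epoxydrim-7-en-12-ol F8. MnO2 in CH2Cl2 oxidises F8 to 9.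

Step 3. The C12 and C15 methyl hydrogens are also δ to the alkoxy radical, so regioisomeric ethers may form, and the product ether can be over-oxidised at C11. The fallback changes the hydrogen abstractor from a free alkoxy radical to a carboxylate-bound metal–oxo species, which strongly prefers secondary over primary C–H. It sets out from 4 (isolated after the Me2S stage of step 2) and comes back at 7. Pinnick oxidation (NaClO2, NaH2PO4, 2-methyl-2-butene, tBuOH–H2O) gives 8α-acetoxydriman-11-oic acid F9. Carboxylate-directed γ-C–H lactonisation with Mn(CF3SO3)2(pdp) (pdp = N,N′-bis(2-pyridylmethyl)-2,2′-bipyrrolidine) and H2O2 in (CF3)2CHOH at 0 °C gives 8α-acetoxydriman-11,1β-olide F10, the rebound placing oxygen on the 1β face. iBu2AlH (1.05 equiv, −78 °C) gives the lactol 8α-acetoxy-1β,11-epoxydriman-11-ol F11. Et3SiH and BF3·OEt2 at −78 °C reduce F11 to 7.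

## Further compounds
F1 | step 7 | (E)-4-(tert-butyldimethylsilyloxy)cinnamoyl chloride | CC(C)(C)[Si](C)(C)Oc1ccc(/C=C/C(Cl)=O)cc1
F2 | step 7 | (E)-4-(tert-butyldimethylsilyloxy)cinnamoyl iodide | CC(C)(C)[Si](C)(C)Oc1ccc(/C=C/C(I)=O)cc1
F3 | step 7 | 1β-[(E)-4-(tert-butyldimethylsilyloxy)cinnamoyloxy]-11-iododrim-7-en-12-al | CC1(C)CC[C@@H](OC(=O)/C=C/c2ccc(O[Si](C)(C)C(C)(C)C)cc2)[C@]2(C)[C@@H](CI)C(C=O)=CC[C@@H]12
F4 | step 7 | dimethyl{[1β-[(E)-4-(tert-butyldimethylsilyloxy)cinnamoyloxy]-12-oxodrim-7-en-11-yl]oxy}sulfonium tetrafluoroborate | CC1(C)CC[C@@H](OC(=O)/C=C/c2ccc(O[Si](C)(C)C(C)(C)C)cc2)[C@]2(C)[C@@H](CO[S+](C)C)C(C=O)=CC[C@@H]12.F[B-](F)(F)F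
F5 | step 4 | 1β,11-epoxydriman-8α-ol | CC1(C)CC[C@H]2OC[C@H]3[C@](C)(O)CC[C@@H]1[C@]23C
F6 | step 4 | 1β,11-epoxydrim-8(12)-ene | CC1(C)CC[C@H]2OC[C@H]3C(=C)CC[C@@H]1[C@]23C
F7 | step 4 | 1β,11:8α,12-diepoxydrimane | CC1(C)CC[C@H]2OC[C@H]3[C@@]4(CO4)CC[C@@H]1[C@]23C
F8 | step 4 | 1β,11-epoxydrim-7-en-12-ol | CC1(C)CC[C@H]2OC[C@H]3C(CO)=CC[C@@H]1[C@]23C
F9 | step 3 | 8α-acetoxydriman-11-oic acid | CC1(C)CCC[C@]2(C)[C@@H](C(=O)O)[C@](C)(OC(C)=O)CC[C@@H]12
F10 | step 3 | 8α-acetoxydriman-11,1β-olide | CC1(C)CC[C@H]2OC(=O)[C@H]3[C@](C)(OC(C)=O)CC[C@@H]1[C@]23C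
F11 | step 3 | 8α-acetoxy-1β,11-epoxydriman-11-ol (lactol, both C11 epimers) | CC1(C)CC[C@H]2OC(O)[C@H]3[C@](C)(OC(C)=O)CC[C@@H]1[C@]23C
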